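**Plan**
- Retrosynthesis: the two phenols are unmasked last and the C4 ketone is traced back to a C4 methyl ether. Ring C is then cut at O1–C2 and C3–C4 into a 4-methoxy ortho-quinone methide of ring A and a 4-silyloxystyrene. Ring A is cut at C4a–C4 (formyl) and C8–C1'' (lavandulyl), back to 5-methoxyresorcinol.
- Enabling feature: ring C (O1, C2, C3, C4, C4a, C8a) shares the C4a–C8a edge with the phloroglucinol-type ring A, so O1=C8a–C4a=C4 is the heterodiene of an ortho-quinone methide and C2–C3 is a former styrene C=C.
- Forward order: the lavandulyl chain is joined to C8 by Negishi coupling, C4 is added by ortho-lithiation/formylation, ring C is closed by the [4+2], and C4 is oxidised to the ketone.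
- Stereochemistry: C2'' comes from an Evans deconjugative alkylation ((S)-lavandulol maps onto 2''R). C2 comes from the chiral phosphoric acid in the cycloaddition. The C4 centre is temporary.

Key step: step 13

Assumption: flavanone numbering (O1, C2–C4, C4a, C5–C8, C8a; lavandulyl carbons double-primed) is used for all bicyclic compounds; "lavandulyl" means 5-methyl-2-(prop-1-en-2-yl)hex-4-en-1-yl.
Assumption: the sense of induction of the chiral phosphoric acid in step 13 cannot be derived from a close analogue; the enantiomer that a trial run shows to give the configuration drawn is meant.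

**Step 1**
Reactants: 1 (S)-4-benzyloxazolidin-2-one; 2 3-methylbut-2-enoyl chloride
Product: 4 (S)-4-benzyl-3-(3-methylbut-2-enoyl)oxazolidin-2-one, via lithium oxazolidinide 3 (not isolated)
Conditions: n-BuLi, THF, −78 °C; then 2, −78 → 0 °C
Reagents that add atoms: none
Why: N-acylation of the lithiated Evans auxiliary with an acid chloride is standard, and the absence of an amine base avoids vinylketene formation and deconjugation of the senecioyl unit.

**Step 2**
Reactants: 4 (S)-4-benzyl-3-(3-methylbut-2-enoyl)oxazolidin-2-one; 5 1-bromo-3-methylbut-2-ene (prenyl bromide)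
Product: 7 (S)-4-benzyl-3-[(2S)-5-methyl-2-(prop-1-en-2-yl)hex-4-enoyl]oxazolidin-2-one, via sodium dienolate 6 (not isolated)
Conditions: NaN(SiMe3)2, THF, −78 °C; then 5, −78 → −40 °C
Reagents that add atoms: none
Why: Evans deconjugative α-alkylation, in which γ-deprotonation gives the chelated (Z)-dienolate that is alkylated at the α-carbon on the face away from the benzyl group, so the (S)-auxiliary sets the (2S) centre that becomes C2'' of the target.

**Step 3**
Reactants: 7 (S)-4-benzyl-3-[(2S)-5-methyl-2-(prop-1-en-2-yl)hex-4-enoyl]oxazolidin-2-one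
Product: 8 (S)-lavandulol [(2S)-5-methyl-2-(prop-1-en-2-yl)hex-4-en-1-ol]
Conditions: LiBH4, MeOH, Et2O, 0 °C
Reagents that add atoms: none
Why: Reductive cleavage of the imide with LiBH4 releases the primary alcohol and the auxiliary without a base strong enough to epimerise or reconjugate the α-isopropenyl centre.

**Step 4**
Reactants: 8 (S)-lavandulol
Product: 9 (S)-lavandulyl iodide [(3S)-3-(iodomethyl)-2,6-dimethylhepta-1,5-diene]
Conditions: I2, PPh3, imidazole, CH2Cl2, 0 → 25 °C
Reagents that add atoms: iodine, II
Why: Appel-type iodination proceeds by SN2 displacement at the primary carbon, so the adjacent stereocentre is not touched.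

**Step 5**
Reactants: 10 5-methoxyresorcinol
Product: 11 1-methoxy-3,5-bis(methoxymethoxy)benzene
Conditions: MeOCH2Cl, i-Pr2NEt, CH2Cl2, 0 → 25 °C
Reagents that add atoms: chloromethyl methyl ether, COCCl
Why: Williamson-type O-alkylation of both phenols with chloromethyl methyl ether installs the two directing groups for the metalations that follow.

**Step 6**
Reactants: 11 1-methoxy-3,5-bis(methoxymethoxy)benzene
Product: 13 2-iodo-5-methoxy-1,3-bis(methoxymethoxy)benzene, via 2-lithioarene 12 (not isolated)
Conditions: n-BuLi, THF, 0 °C; then I2, −78 → 25 °C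
Reagents that add atoms: iodine, II
Why: Directed ortho-metalation, in which the C2 hydrogen between the two chelating methoxymethyl ethers is the kinetically most acidic ring position (the sites next to the weaker methoxy director are not expected to compete), followed by iodinolysis of the aryllithium.

**Step 7**
Reactants: 9 (S)-lavandulyl iodide; 13 2-iodo-5-methoxy-1,3-bis(methoxymethoxy)benzene
Product: 15 5-methoxy-1,3-bis(methoxymethoxy)-2-[(2R)-lavandulyl]benzene, via alkylzinc iodide 14 (not isolated)
Conditions: 9, Zn dust, LiCl, THF, 25 → 40 °C; then 13, Pd(OAc)2 (cat.), 2-dicyclohexylphosphino-2',6'-dimethoxybiphenyl (cat.), THF, 25 → 50 °C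
Reagents that add atoms: none
Why: Negishi sp3–sp2 coupling, in which LiCl-assisted zinc insertion gives a primary alkylzinc whose stereocentre is one carbon away from the metal and the electron-rich biarylphosphine on zerovalent palladium makes oxidative addition into the di-ortho-substituted iodide and reductive elimination faster than β-hydride elimination, so C2'' is carried through unchanged (its descriptor becomes R only because the CIP priorities change).

**Step 8**
Reactants: 15 5-methoxy-1,3-bis(methoxymethoxy)-2-[(2R)-lavandulyl]benzene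
Product: 17 6-methoxy-2,4-bis(methoxymethoxy)-3-[(2R)-lavandulyl]benzaldehyde, via aryllithium 16 (not isolated)
Conditions: n-BuLi, N,N,N',N'-tetramethylethylenediamine, THF, −20 → 0 °C; then DMF, 0 → 25 °C
Reagents that add atoms: N,N-dimethylformamide, CN(C)C=O
Why: Second directed ortho-metalation, in which the two remaining ring hydrogens are equivalent and each lies between a methoxymethoxy and a methoxy group, so lithiation and formylation with DMF can give only one aldehyde, while the isolated alkenes and the hindered benzylic CH2 are not expected to be deprotonated.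

**Step 9**
Reactants: 17 6-methoxy-2,4-bis(methoxymethoxy)-3-[(2R)-lavandulyl]benzaldehyde
Product: 18 2,4-dihydroxy-6-methoxy-3-[(2R)-lavandulyl]benzaldehyde
Conditions: HCl (1 M in MeOH), 25 → 40 °C
Reagents that add atoms: none
Why: Acid-catalysed methanolysis of the two methoxymethyl acetals, in which the formyl group lowers the nucleophilicity of ring and phenols so that dilute methanolic HCl, as used routinely on prenylated phenols, should not induce chroman formation with the isopropenyl group.

**Step 10**
Reactants: 18 2,4-dihydroxy-6-methoxy-3-[(2R)-lavandulyl]benzaldehyde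
Product: 19 4-(tert-butyldimethylsilyloxy)-2-hydroxy-6-methoxy-3-[(2R)-lavandulyl]benzaldehyde
Conditions: t-BuMe2SiCl (1 equiv), imidazole, DMF, 0 °C
Reagents that add atoms: tert-butyldimethylsilyl chloride, CC(C)(C)[Si](C)(C)Cl
Why: Selective silylation, in which the 2-hydroxyl is held in a hydrogen bond to the formyl group and flanked by two substituents, so the more acidic, unchelated 4-hydroxyl para to the aldehyde is expected to be the only one silylated.

**Step 11**
Reactants: 19 4-(tert-butyldimethylsilyloxy)-2-hydroxy-6-methoxy-3-[(2R)-lavandulyl]benzaldehyde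
Product: 20 3-(tert-butyldimethylsilyloxy)-6-(dimethoxymethyl)-5-methoxy-2-[(2R)-lavandulyl]phenol
Conditions: HC(OMe)3, MeOH, pyridinium p-toluenesulfonate (cat.), 25 °C; then Et3N, evaporation
Reagents that add atoms: trimethyl orthoformate, COC(OC)OC; methanol, CO (co-solvent, exchanges into the same methoxy groups)
Why: Acid-catalysed acetalisation driven by the orthoformate, with the acid quenched by Et3N before evaporation because the acetal of this electron-rich salicylaldehyde is sensitive, the crude product being used directly.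

**Step 12**
Reactants: 21 4-(tert-butyldimethylsilyloxy)benzaldehyde
Product: 22 4-(tert-butyldimethylsilyloxy)styrene
Conditions: Ph3PCH3Br, n-BuLi, THF, 0 °C; then 21, −78 → 25 °C
Reagents that add atoms: methyltriphenylphosphonium bromide, C[P+](c1ccccc1)(c1ccccc1)c1ccccc1.[Br-]
Why: Wittig methylenation with the preformed non-stabilised ylide, made with a slight deficit of n-BuLi so that no free base reaches the aryl silyl ether.

**Step 13**
Reactants: 20 3-(tert-butyldimethylsilyloxy)-6-(dimethoxymethyl)-5-methoxy-2-[(2R)-lavandulyl]phenol; 22 4-(tert-butyldimethylsilyloxy)styrene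
Product: 24 (2S,4S)-7-(tert-butyldimethylsilyloxy)-2-[4-(tert-butyldimethylsilyloxy)phenyl]-4,5-dimethoxy-8-[(2R)-lavandulyl]chromane (2,4-cis), via ortho-quinone methide 23 (not isolated)
Conditions: 3,3'-bis(2,4,6-triisopropylphenyl)-1,1'-binaphthyl-2,2'-diyl hydrogen phosphate (10 mol %, the enantiomer that delivers 2S,4S), 22 (3 equiv), 5 Å MS, PhMe, −20 → 0 °C
Reagents that add atoms: none
Why: Proposed new method: the chiral acid ionises acetal 20 with loss of methanol to the hydrogen-bonded ion pair of the O-protonated 4-methoxy ortho-quinone methide 23 (an O-methyl oxocarbenium ion stabilised by the three oxygens of ring A), the CH2 terminus of styrene 22 attacks C4, and the 4-silyloxybenzyl cation that results at C2 is captured by O1. The closest known reaction types are the achiral acid-promoted [4+2] of salicylaldehyde acetals with styrenes, which gives 2,4-cis-4-alkoxyflavans, and chiral phosphoric acid-controlled cycloadditions of ortho-quinone methides with alkenes that carry a hydrogen-bond donor; an enantioselective intermolecular case with a simple styrene is the untested part. Ring C, the only ring formed, closes as a six-membered ring in a polar, asynchronous inverse-demand hetero-Diels–Alder mode, C3–C4 first and O1–C2 second. The C4 centre is set by the face of the planar cation that the phosphate, bound to the C8a hydroxyl beside the bulky C8 lavandulyl group, leaves open, and the C2 centre follows from it through the endo-type closure that places aryl and methoxy cis, so C2 is under catalyst control and is not expected to feel the remote C2'' centre. Regiochemistry is fixed by polarity (nucleophilic styrene terminus to the electrophilic C4), and the chemoselectivity needed, styrene 22 ahead of the two lavandulyl alkenes and of the product ether, is secured by the donor para-silyloxy group, the excess of 22 and the weak acid at low temperature. Any 2,4-trans isomer is to be removed by chromatography before step 14, because it would deliver the wrong C2 configuration once C4 is oxidised.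

**Step 14**
Reactants: 24 (2S,4S)-7-(tert-butyldimethylsilyloxy)-2-[4-(tert-butyldimethylsilyloxy)phenyl]-4,5-dimethoxy-8-[(2R)-lavandulyl]chromane
Product: 25 (2S)-7-(tert-butyldimethylsilyloxy)-2-[4-(tert-butyldimethylsilyloxy)phenyl]-5-methoxy-8-[(2R)-lavandulyl]chroman-4-one
Conditions: 2,3-dichloro-5,6-dicyano-1,4-benzoquinone (DDQ), CH2Cl2/pH 7 phosphate buffer, 0 °C
Reagents that add atoms: water, O
Why: DDQ oxidation of an electron-rich benzylic ether, as in the oxidative cleavage of alkoxybenzyl ethers, in which hydride is abstracted from C4 (activated by its own methoxy group and by the three oxygens of ring A far more than the C1'' methylene or C2–H) and water converts the oxocarbenium ion into the ketone with loss of methanol, the buffered medium leaving C2 untouched.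

**Step 15**
Reactants: 25 (2S)-7-(tert-butyldimethylsilyloxy)-2-[4-(tert-butyldimethylsilyloxy)phenyl]-5-methoxy-8-[(2R)-lavandulyl]chroman-4-one
Product: 26 kushenol U [(2S)-7-hydroxy-2-(4-hydroxyphenyl)-5-methoxy-8-[(2R)-lavandulyl]chroman-4-one]
Conditions: HF·pyridine, pyridine, THF, 0 → 25 °C
Reagents that add atoms: none
Why: Fluoride-mediated cleavage of both aryl silyl ethers under buffered, weakly acidic conditions, which avoid the phenoxide-triggered retro-oxa-Michael opening that would racemise C2 and do not protonate the lavandulyl alkenes.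

**Compound list**
1 | (S)-4-benzyloxazolidin-2-one | O=C1N[C@@H](Cc2ccccc2)CO1 | starting material
2 | 3-methylbut-2-enoyl chloride | CC(C)=CC(=O)Cl | starting material
3 | lithium (S)-4-benzyl-2-oxooxazolidin-3-ide | [Li+].O=C1[N-][C@@H](Cc2ccccc2)CO1 | intermediate (not isolated)
4 | (S)-4-benzyl-3-(3-methylbut-2-enoyl)oxazolidin-2-one | CC(C)=CC(=O)N1[C@@H](Cc2ccccc2)COC1=O | intermediate
5 | 1-bromo-3-methylbut-2-ene (prenyl bromide) | CC(C)=CCBr | starting material
6 | sodium (Z)-dienolate of 4 | [Na+].C=C(C)/C=C(\[O-])N1[C@@H](Cc2ccccc2)COC1=O | intermediate (not isolated)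
7 | (S)-4-benzyl-3-[(2S)-5-methyl-2-(prop-1-en-2-yl)hex-4-enoyl]oxazolidin-2-one | C=C(C)[C@H](CC=C(C)C)C(=O)N1[C@@H](Cc2ccccc2)COC1=O | intermediate
8 | (S)-lavandulol, (2S)-5-methyl-2-(prop-1-en-2-yl)hex-4-en-1-ol | C=C(C)[C@H](CC=C(C)C)CO | intermediate
9 | (S)-lavandulyl iodide, (3S)-3-(iodomethyl)-2,6-dimethylhepta-1,5-diene | C=C(C)[C@H](CC=C(C)C)CI | intermediate
10 | 5-methoxyresorcinol | COc1cc(O)cc(O)c1 | starting material
11 | 1-methoxy-3,5-bis(methoxymethoxy)benzene | COCOc1cc(OC)cc(OCOC)c1 | intermediate
12 | 2-lithio-5-methoxy-1,3-bis(methoxymethoxy)benzene | [Li]c1c(OCOC)cc(OC)cc1OCOC | intermediate (not isolated)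
13 | 2-iodo-5-methoxy-1,3-bis(methoxymethoxy)benzene | COCOc1cc(OC)cc(OCOC)c1I | intermediate
14 | [(2S)-5-methyl-2-(prop-1-en-2-yl)hex-4-en-1-yl]zinc iodide | C=C(C)[C@H](CC=C(C)C)C[Zn]I | intermediate (not isolated)
15 | 5-methoxy-1,3-bis(methoxymethoxy)-2-[(2R)-5-methyl-2-(prop-1-en-2-yl)hex-4-en-1-yl]benzene | C=C(C)[C@H](CC=C(C)C)Cc1c(OCOC)cc(OC)cc1OCOC | intermediate
16 | 4-lithio derivative of 15 (lithium between methoxymethoxy and methoxy) | C=C(C)[C@H](CC=C(C)C)Cc1c(OCOC)cc(OC)c([Li])c1OCOC | intermediate (not isolated)
17 | 6-methoxy-2,4-bis(methoxymethoxy)-3-[(2R)-lavandulyl]benzaldehyde | C=C(C)[C@H](CC=C(C)C)Cc1c(OCOC)cc(OC)c(C=O)c1OCOC | intermediate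
18 | 2,4-dihydroxy-6-methoxy-3-[(2R)-lavandulyl]benzaldehyde | C=C(C)[C@H](CC=C(C)C)Cc1c(O)cc(OC)c(C=O)c1O | intermediate
19 | 4-(tert-butyldimethylsilyloxy)-2-hydroxy-6-methoxy-3-[(2R)-lavandulyl]benzaldehyde | C=C(C)[C@H](CC=C(C)C)Cc1c(O[Si](C)(C)C(C)(C)C)cc(OC)c(C=O)c1O | intermediate
20 | 3-(tert-butyldimethylsilyloxy)-6-(dimethoxymethyl)-5-methoxy-2-[(2R)-lavandulyl]phenol | C=C(C)[C@H](CC=C(C)C)Cc1c(O[Si](C)(C)C(C)(C)C)cc(OC)c(C(OC)OC)c1O | intermediate
21 | 4-(tert-butyldimethylsilyloxy)benzaldehyde | O=Cc1ccc(O[Si](C)(C)C(C)(C)C)cc1 | starting material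
22 | 4-(tert-butyldimethylsilyloxy)styrene | C=Cc1ccc(O[Si](C)(C)C(C)(C)C)cc1 | intermediate
23 | 3-(tert-butyldimethylsilyloxy)-5-methoxy-6-(methoxymethylidene)-2-[(2R)-lavandulyl]cyclohexa-2,4-dien-1-one (ortho-quinone methide, exocyclic geometry left open) | C=C(C)[C@H](CC=C(C)C)CC1=C(O[Si](C)(C)C(C)(C)C)C=C(OC)C(=COC)C1=O | intermediate (not isolated)
24 | (2S,4S)-7-(tert-butyldimethylsilyloxy)-2-[4-(tert-butyldimethylsilyloxy)phenyl]-4,5-dimethoxy-8-[(2R)-lavandulyl]chromane | C=C(C)[C@H](CC=C(C)C)Cc1c(O[Si](C)(C)C(C)(C)C)cc(OC)c2c1O[C@H](c1ccc(O[Si](C)(C)C(C)(C)C)cc1)C[C@@H]2OC | intermediate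
25 | (2S)-7-(tert-butyldimethylsilyloxy)-2-[4-(tert-butyldimethylsilyloxy)phenyl]-5-methoxy-8-[(2R)-lavandulyl]chroman-4-one | C=C(C)[C@H](CC=C(C)C)Cc1c(O[Si](C)(C)C(C)(C)C)cc(OC)c2c1O[C@H](c1ccc(O[Si](C)(C)C(C)(C)C)cc1)CC2=O | intermediate
26 | kushenol U, (2S)-7-hydroxy-2-(4-hydroxyphenyl)-5-methoxy-8-[(2R)-lavandulyl]chroman-4-one | C=C(C)[C@H](CC=C(C)C)Cc1c(O)cc(OC)c2c1O[C@H](c1ccc(O)cc1)CC2=O | target

**Step count**
Total: 15 steps. Longest linear sequence: 12 steps (steps 1–4, 7–11, 13–15, from the oxazolidinone 1).

**Steps most likely to fail**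

1. Step 13, the one step that goes beyond known chemistry. What may go wrong: poor facial discrimination of the ion-paired cation, because the styrene has no hydrogen-bond donor to anchor it to the phosphate, giving both C2 configurations; or ionisation too slow with so weak an acid. Fallback (known chemistry only), setting out from 20 and 22: the cycloaddition is run with an achiral acid (diphenyl hydrogen phosphate, 5 Å MS, CH2Cl2), the known stereorandom mode, which should give 24 together with the other cis diastereomer (2R,4R)-7-(tert-butyldimethylsilyloxy)-2-[4-(tert-butyldimethylsilyloxy)phenyl]-4,5-dimethoxy-8-[(2R)-lavandulyl]chromane F1. Oxidation of the mixture with DDQ as in step 14 should give 25 and the (2R)-configured bis-silyl flavanone F2. A kinetic resolution by Noyori asymmetric transfer hydrogenation (RuCl[(R,R)-TsNCH(Ph)CH(Ph)NH2](p-cymene), HCO2H/Et3N) should then reduce the (2R)-epimer to the 2,4-cis (2R,4R)-flavan-4-ol F3 and leave the (2S)-ketone, which is separated by chromatography. The route is rejoined at 25.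

2. Step 7. What may go wrong: β-hydride elimination from the alkylpalladium intermediate (the β-hydrogen is allylic), slow coupling at the di-ortho-substituted iodide, or a radical vinyl shift during zinc insertion that scrambles the chain. Fallback, setting out from 9 and 13: a B-alkyl Suzuki–Miyaura coupling replaces the zinc route. Iodine–lithium exchange on 9 (t-BuLi, Et2O, −78 °C) gives the alkyllithium [(2S)-5-methyl-2-(prop-1-en-2-yl)hex-4-en-1-yl]lithium F4, which is trapped with B-methoxy-9-borabicyclo[3.3.1]nonane to give the lithium B-alkyl-B-methoxy borinate F5. This is coupled with 13 (PdCl2[1,1'-bis(diphenylphosphino)ferrocene], K3PO4, DMF/THF, 50 °C), and the route is rejoined at 15.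

3. Step 14. What may go wrong: sluggish hydride abstraction if the peri 5-methoxy group forces the C4–H bond out of alignment with ring A, followed by over-oxidation at the C1'' methylene or at C2–H on forcing. Fallback, setting out from 24: the oxidation is split into solvolysis and alcohol oxidation. Mild acid hydrolysis through the same stabilised C4 cation (pyridinium p-toluenesulfonate, THF/H2O) exchanges the methoxy group for hydroxyl to give (2S)-7-(tert-butyldimethylsilyloxy)-2-[4-(tert-butyldimethylsilyloxy)phenyl]-5-methoxy-8-[(2R)-lavandulyl]chroman-4-ol F6 (either C4 epimer serves). Dess–Martin periodinane (1,1,1-triacetoxy-1,1-dihydro-1,2-benziodoxol-3(1H)-one) in CH2Cl2 with NaHCO3 then gives the ketone, and the route is rejoined at 25.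

**Further compounds**
F1 | step 13 | (2R,4R)-7-(tert-butyldimethylsilyloxy)-2-[4-(tert-butyldimethylsilyloxy)phenyl]-4,5-dimethoxy-8-[(2R)-lavandulyl]chromane | C=C(C)[C@H](CC=C(C)C)Cc1c(O[Si](C)(C)C(C)(C)C)cc(OC)c2c1O[C@@H](c1ccc(O[Si](C)(C)C(C)(C)C)cc1)C[C@H]2OC
F2 | step 13 | (2R)-7-(tert-butyldimethylsilyloxy)-2-[4-(tert-butyldimethylsilyloxy)phenyl]-5-methoxy-8-[(2R)-lavandulyl]chroman-4-one | C=C(C)[C@H](CC=C(C)C)Cc1c(O[Si](C)(C)C(C)(C)C)cc(OC)c2c1O[C@@H](c1ccc(O[Si](C)(C)C(C)(C)C)cc1)CC2=O
F3 | step 13 | (2R,4R)-7-(tert-butyldimethylsilyloxy)-2-[4-(tert-butyldimethylsilyloxy)phenyl]-5-methoxy-8-[(2R)-lavandulyl]chroman-4-ol | C=C(C)[C@H](CC=C(C)C)Cc1c(O[Si](C)(C)C(C)(C)C)cc(OC)c2c1O[C@@H](c1ccc(O[Si](C)(C)C(C)(C)C)cc1)C[C@H]2O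
F4 | step 7 | [(2S)-5-methyl-2-(prop-1-en-2-yl)hex-4-en-1-yl]lithium | C=C(C)[C@H](CC=C(C)C)C[Li]
F5 | step 7 | lithium 9-methoxy-9-[(2S)-5-methyl-2-(prop-1-en-2-yl)hex-4-en-1-yl]-9-borabicyclo[3.3.1]nonan-9-uide | [Li+].C=C(C)[C@H](CC=C(C)C)C[B-]1(OC)C2CCCC1CCC2
F6 | step 14 | (2S)-7-(tert-butyldimethylsilyloxy)-2-[4-(tert-butyldimethylsilyloxy)phenyl]-5-methoxy-8-[(2R)-lavandulyl]chroman-4-ol (C4 epimers) | C=C(C)[C@H](CC=C(C)C)Cc1c(O[Si](C)(C)C(C)(C)C)cc(OC)c2c1O[C@H](c1ccc(O[Si](C)(C)C(C)(C)C)cc1)CC2O
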